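**Assumption:** the target SMILES has no stereocentre and no other stereogenic element, so "the single enantiomer given" is the one achiral compound and no stereocontrol is needed.

## Retrosynthetic overview

1. Target 14 ⇐ bis-coumarin 13 by BCl3 cleavage of two isopropyl ethers; the methyl ether stays.
2. 13 ⇐ bis-phenol 10 + 2 × propiolic acid 11: a two-directional Pd(II) C–H alkenylation/lactonisation closes both pyranone rings last, in one flask (ring B probably first, then ring A).
3. 10 ⇐ dialdehyde 8 by double Baeyer–Villiger oxidation: each CHO first activates the SNAr, then becomes a lactone oxygen.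
4. 8 ⇐ salicylaldehyde 6 + 2-fluoro-3-methoxybenzaldehyde 7 by SNAr: the tetra-ortho-substituted diaryl ether is made early on simple benzenes, not by a late Ullmann coupling of two coumarins.
5. 6 ⇐ 2,4-dihydroxybenzaldehyde 1 (isopropylation, Dakin-type oxidation, ortho-formylation); both benzene rings are bought.

## Route

Step 1
Reactants: 1 2,4-dihydroxybenzaldehyde
Product: 2 2,4-diisopropoxybenzaldehyde
Conditions: i-PrBr (3 equiv), K2CO3 (3 equiv), KI (cat.), DMF, 70 °C
Reagents that add atoms: 2-bromopropane, CC(C)Br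
Why: Williamson ether synthesis; excess halide and warm DMF also alkylate the hydrogen-bonded 2-OH, and isopropyl is chosen because it survives peracid, base and TFA yet is later cleaved by BCl3 without touching OMe.

Step 2
Reactants: 2 2,4-diisopropoxybenzaldehyde
Product: 4 2,4-diisopropoxyphenol, via 2,4-diisopropoxyphenyl formate 3 (not isolated)
Conditions: mCPBA (1.3 equiv), CH2Cl2, 0 °C to rt; aq Na2SO3 wash; then K2CO3 (cat.), MeOH, rt
Reagents that add atoms: mCPBA, OOC(=O)c1cccc(Cl)c1
Why: Baeyer–Villiger (Dakin-type) oxidation; the ortho- and para-alkoxy groups make the aryl group migrate in preference to H, giving the formate, which is methanolysed to the phenol.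

Step 3
Reactants: 4 2,4-diisopropoxyphenol
Product: 6 2-hydroxy-3,5-diisopropoxybenzaldehyde, via 2-(hydroxymethyl)-4,6-diisopropoxyphenol 5 (not isolated)
Conditions: MgCl2 (2 equiv), Et3N (4 equiv), (CH2O)n (6 equiv), MeCN, reflux; aq HCl work-up
Reagents that add atoms: paraformaldehyde (formaldehyde), C=O
Why: Casnati–Skattebøl magnesium-phenoxide ortho-formylation; the chelate delivers formaldehyde to the only free ortho position, and the hydroxymethyl intermediate is oxidised in situ by hydride transfer to a second formaldehyde.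

Step 4
Reactants: 6 2-hydroxy-3,5-diisopropoxybenzaldehyde; 7 2-fluoro-3-methoxybenzaldehyde
Product: 8 2-(2-formyl-6-methoxyphenoxy)-3,5-diisopropoxybenzaldehyde
Conditions: Cs2CO3 (1.5 equiv), DMSO, 110 °C, Ar
Reagents that add atoms: none
Why: SNAr (addition–elimination) at the fluoride activated by the ortho-formyl group; the phenoxide attacks perpendicular to the ring plane so the flanking OMe and CHO are tolerated, and the para-alkoxy group of 6 raises its nucleophilicity.

Step 5
Reactants: 8 2-(2-formyl-6-methoxyphenoxy)-3,5-diisopropoxybenzaldehyde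
Product: 10 2-(2-hydroxy-6-methoxyphenoxy)-3,5-diisopropoxyphenol, via 2-(2-formyloxy-6-methoxyphenoxy)-3,5-diisopropoxyphenyl formate 9 (not isolated)
Conditions: mCPBA (3 equiv), CH2Cl2, 0 °C to rt; aq Na2SO3 wash; then K2CO3 (cat.), MeOH, rt, Ar
Reagents that add atoms: mCPBA, OOC(=O)c1cccc(Cl)c1
Why: Two-directional Baeyer–Villiger oxidation; each formyl group has an ortho-aryloxy donor that favours aryl migration, and the peracid is destroyed before the electron-rich bis-phenol is released from its formates.

Step 6
Reactants: 10 2-(2-hydroxy-6-methoxyphenoxy)-3,5-diisopropoxyphenol; 11 propiolic acid (3 equiv)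
Product: 13 5,7-diisopropoxy-8-[(7-methoxy-2-oxo-2H-chromen-8-yl)oxy]-2H-chromen-2-one, via 8-(2-hydroxy-6-methoxyphenoxy)-5,7-diisopropoxycoumarin 12 (not isolated)
Conditions: Pd(OAc)2 (5 mol %), TFA/CH2Cl2 3:1, rt, 24–48 h
Reagents that add atoms: none
Why: Key step, a double Fujiwara–Kitamura Pd(II) hydroarylation of propiolic acid followed by lactonisation (Pechmann-type coumarin synthesis). On ring B the only carbon ortho to the single free OH is also ortho/para to the two alkoxy groups, and the alternative site between two OiPr groups is shielded and cannot lactonise; on ring A the carbon ortho to OH and para to OMe reacts, as 3-methoxyphenol gives 7-methoxycoumarin. Only one OH per ring is free, so the lactone regiochemistry is unambiguous.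

Step 7
Reactants: 13 5,7-diisopropoxy-8-[(7-methoxy-2-oxo-2H-chromen-8-yl)oxy]-2H-chromen-2-one
Product: 14 5,7-dihydroxy-8-[(7-methoxy-2-oxo-2H-chromen-8-yl)oxy]-2H-chromen-2-one (target)
Conditions: BCl3 (1 M in CH2Cl2, 6 equiv), CH2Cl2, −78 to 0 °C; then MeOH/H2O
Reagents that add atoms: none
Why: Lewis-acid dealkylation; BCl3 cleaves secondary (isopropyl) aryl ethers through an SN1-like C–O scission far faster than methyl ethers, and the lactones and the diaryl ether are inert at this temperature.

## Compound list

1 | 2,4-dihydroxybenzaldehyde | O=Cc1ccc(O)cc1O | starting material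
2 | 2,4-diisopropoxybenzaldehyde | CC(C)Oc1ccc(C=O)c(OC(C)C)c1 | intermediate
3 | 2,4-diisopropoxyphenyl formate | CC(C)Oc1ccc(OC=O)c(OC(C)C)c1 | intermediate
4 | 2,4-diisopropoxyphenol | CC(C)Oc1ccc(O)c(OC(C)C)c1 | intermediate
5 | 2-(hydroxymethyl)-4,6-diisopropoxyphenol | OCc1cc(OC(C)C)cc(OC(C)C)c1O | intermediate
6 | 2-hydroxy-3,5-diisopropoxybenzaldehyde | O=Cc1cc(OC(C)C)cc(OC(C)C)c1O | intermediate
7 | 2-fluoro-3-methoxybenzaldehyde | COc1cccc(C=O)c1F | starting material
8 | 2-(2-formyl-6-methoxyphenoxy)-3,5-diisopropoxybenzaldehyde | COc1cccc(C=O)c1Oc1c(C=O)cc(OC(C)C)cc1OC(C)C | intermediate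
9 | 2-(2-formyloxy-6-methoxyphenoxy)-3,5-diisopropoxyphenyl formate | COc1cccc(OC=O)c1Oc1c(OC=O)cc(OC(C)C)cc1OC(C)C | intermediate
10 | 2-(2-hydroxy-6-methoxyphenoxy)-3,5-diisopropoxyphenol | COc1cccc(O)c1Oc1c(O)cc(OC(C)C)cc1OC(C)C | intermediate
11 | propiolic acid | C#CC(=O)O | starting material
12 | 8-(2-hydroxy-6-methoxyphenoxy)-5,7-diisopropoxy-2H-chromen-2-one | COc1cccc(O)c1Oc1c(OC(C)C)cc(OC(C)C)c2ccc(=O)oc12 | intermediate
13 | 5,7-diisopropoxy-8-[(7-methoxy-2-oxo-2H-chromen-8-yl)oxy]-2H-chromen-2-one | COc1ccc2ccc(=O)oc2c1Oc1c(OC(C)C)cc(OC(C)C)c2ccc(=O)oc12 | intermediate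
14 | 5,7-dihydroxy-8-[(7-methoxy-2-oxo-2H-chromen-8-yl)oxy]-2H-chromen-2-one | COc1ccc2ccc(=O)oc2c1Oc1c(O)cc(O)c2ccc(=O)oc12 | target

## Step count and risks

Total step count: 7. Longest linear sequence: 7 steps (1 → 14); 7 and 11 are bought and enter at steps 4 and 6.

The three steps most likely to fail:

**Step 4 (SNAr to a tetra-ortho-substituted diaryl ether).** The phenoxide of 6 is hindered and attenuated by its ortho-formyl group, and the fluoride of 7 has only one activating group. Fallback: the C–O bond is made by copper catalysis instead of addition–elimination. Compound 6 is coupled with commercial 2-bromo-3-methoxybenzaldehyde (CuI, picolinic acid, K3PO4, DMSO, 100 °C), an Ullmann-type coupling in which the ortho-formyl group of the bromide assists oxidative addition. This fallback sets out from 6, makes no new compound (F0) and comes back to the route at 8.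

**Step 5 (double Baeyer–Villiger).** Each aldehyde has only one ortho donor, so H-migration to the carboxylic acid can compete, and ring B is easily over-oxidised. Fallback: the formyl groups are turned into acetyl groups, for which H-migration is impossible. Setting out from 8, MeMgBr (THF, 0 °C) gives 1-[2-[2-(1-hydroxyethyl)-6-methoxyphenoxy]-3,5-diisopropoxyphenyl]ethanol F1 as a diastereomer mixture. Dess–Martin periodinane oxidises it to 1-[2-(2-acetyl-6-methoxyphenoxy)-3,5-diisopropoxyphenyl]ethanone F2. Baeyer–Villiger oxidation (mCPBA, cat. TFA, CH2Cl2, reflux) then gives 2-(2-acetoxy-6-methoxyphenoxy)-3,5-diisopropoxyphenyl acetate F3, and K2CO3/MeOH methanolysis comes back to the route at 10.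

**Step 6 (double Pd-catalysed annulation).** Alkenylation para to OH, incomplete reaction of the less electron-rich ring A, or a second alkenylation of ring B would lower the yield. Fallback: the C3 unit is built by carbonyl olefination instead of C–H alkenylation. Setting out from 10, magnesium-mediated double ortho-formylation (MgCl2, Et3N, (CH2O)n, MeCN, reflux) gives 3-(3-formyl-2-hydroxy-6-methoxyphenoxy)-2-hydroxy-4,6-diisopropoxybenzaldehyde F4. Wittig olefination with Ph3P=CHCO2Et in refluxing N,N-diethylaniline gives the bis-cinnamate diethyl ester F5, which isomerises and lactonises at that temperature and comes back to the route at 13.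

## Further compounds

F0 | step 4 | none | none
F1 | step 5 | 1-[2-[2-(1-hydroxyethyl)-6-methoxyphenoxy]-3,5-diisopropoxyphenyl]ethanol (diastereomer mixture) | COc1cccc(C(C)O)c1Oc1c(C(C)O)cc(OC(C)C)cc1OC(C)C
F2 | step 5 | 1-[2-(2-acetyl-6-methoxyphenoxy)-3,5-diisopropoxyphenyl]ethanone | COc1cccc(C(C)=O)c1Oc1c(C(C)=O)cc(OC(C)C)cc1OC(C)C
F3 | step 5 | 2-(2-acetoxy-6-methoxyphenoxy)-3,5-diisopropoxyphenyl acetate | COc1cccc(OC(C)=O)c1Oc1c(OC(C)=O)cc(OC(C)C)cc1OC(C)C
F4 | step 6 | 3-(3-formyl-2-hydroxy-6-methoxyphenoxy)-2-hydroxy-4,6-diisopropoxybenzaldehyde | COc1ccc(C=O)c(O)c1Oc1c(O)c(C=O)c(OC(C)C)cc1OC(C)C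
F5 | step 6 | diethyl (E,E)-bis-cinnamate: ethyl (E)-3-[3-[3-[(E)-3-ethoxy-3-oxoprop-1-enyl]-2-hydroxy-4,6-diisopropoxyphenoxy]-2-hydroxy-4-methoxyphenyl]acrylate | CCOC(=O)/C=C/c1ccc(OC)c(Oc2c(O)c(/C=C/C(=O)OCC)c(OC(C)C)cc2OC(C)C)c1O
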